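**Retrosynthetic overview**
- Ring atoms are called ring C1 (carries the side chain), C2 (CH3), C3–C5 (CH2) and C6 (CMe2); side-chain atoms are chain C1–C10 as in the systematic name of the target.
- The butenolide comes from a 3-substituted furan (singlet oxygen, then NaBH4). The Z chain C3=C4 olefin with its CH2OH and the chain C1 carbinol come from reductive opening of a temporary α-alkyl dihydropyranone closed by RCM. Chain C1 (R) is set by Brown allylation of furan-3-carbaldehyde.
- Chain C5–C6 is made by alkylating β-monocyclofarnesyl bromide with the dianion of methallyl alcohol.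
- The cyclohexene is made by a Diels–Alder reaction of an acyclic 1,1,2,3-tetrasubstituted diene (ring C3=C2–C1=C6) with acrolein as an ethylene equivalent (ring C4, C5), forming ring C3–C4 and C5–C6 together; the formyl group is then removed by decarbonylation. The enabling feature is the tetrasubstituted ring C1=C2 olefin flanked by C3H2 and quaternary C6Me2, bridged by the substituent-free C4H2–C5H2 unit: a cyclohexene retron whose dienophile is plain ethylene and which has no ring stereocentre.
- The diene comes from B-alkyl Suzuki coupling of 2,4-dimethylpenta-1,3-dien-3-yl triflate with a C6 dienol ether. Ring order: cyclohexene (step 6), temporary dihydropyranone (step 15, opened in step 16), butenolide from the furan ring (steps 17–18).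

Key step: step 6

Remark: compounds 1, 2, 6, 11, 16, 21 and 22 are taken as catalogue materials (22 as its 1 M pentane solution; it can also be generated from the corresponding B-methoxy compound and allylmagnesium bromide).

Step 1
Reactants: 1 N-methoxy-N,2-dimethylpropanamide; 2 isopropenylmagnesium bromide
Product: 3 2,4-dimethylpent-1-en-3-one
Conditions: THF, 0 °C to rt; inverse quench into cold 1 M HCl
Reagents that add atoms: none
Why: Weinreb ketone synthesis, in which the chelated tetrahedral magnesium intermediate survives until the quench so that the vinyl Grignard reagent adds only once, and the acidic quench keeps the freed amine off the enone.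

Step 2
Reactants: 3 2,4-dimethylpent-1-en-3-one
Product: 5 2,4-dimethylpenta-1,3-dien-3-yl trifluoromethanesulfonate, via potassium dienolate 4 (not isolated)
Conditions: KN(SiMe3)2, THF, −78 °C; then PhNTf2, −78 to 0 °C
Reagents that add atoms: N-phenylbis(trifluoromethanesulfonimide), O=S(=O)(N(c1ccccc1)S(=O)(=O)C(F)(F)F)C(F)(F)F
Why: Kinetic enolisation can only occur at the isopropyl C–H (the other side is vinylic), and O-triflation of the cross-conjugated dienolate is the standard route to 2-triflyloxy-1,3-dienes; the enolate carbon carries two methyl groups, so no olefin geometry arises.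

Step 3
Reactants: 6 (2E)-3-methylpent-2-en-4-yn-1-ol
Product: 7 tert-butyl(dimethyl){[(2E)-3-methylpent-2-en-4-yn-1-yl]oxy}silane
Conditions: TBSCl, imidazole, CH2Cl2, 0 °C to rt
Reagents that add atoms: tert-butyldimethylsilyl chloride, CC(C)(C)[Si](C)(C)Cl
Why: Standard silylation of a primary allylic alcohol, which masks the hydroxyl group for the borane, Lewis acid and rhodium steps.

Step 4
Reactants: 7 tert-butyl(dimethyl){[(2E)-3-methylpent-2-en-4-yn-1-yl]oxy}silane
Product: 8 tert-butyl(dimethyl){[(2E)-3-methylpenta-2,4-dien-1-yl]oxy}silane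
Conditions: H2 (1 atm), Pd/CaCO3 poisoned with Pb(OAc)2 (Lindlar catalyst), quinoline, hexane, rt, stopped after one equivalent of H2
Reagents that add atoms: none
Why: Lindlar semi-hydrogenation of a terminal conjugated enyne should stop at the 1,3-diene and leave the E-trisubstituted olefin untouched.

Step 5
Reactants: 8 tert-butyl(dimethyl){[(2E)-3-methylpenta-2,4-dien-1-yl]oxy}silane; 5 2,4-dimethylpenta-1,3-dien-3-yl trifluoromethanesulfonate
Product: 10 tert-butyl{[(2E)-3,7-dimethyl-6-(prop-1-en-2-yl)octa-2,6-dien-1-yl]oxy}dimethylsilane, via alkylborane 9 (not isolated)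
Conditions: 9-BBN, THF, 0 °C to rt; then 5, PdCl2(dppf) (5 mol%), 3 M aqueous K3PO4, DMF, 50 °C
Reagents that add atoms: none
Why: 9-BBN hydroborates the monosubstituted terminus of the 1,3-diene anti-Markovnikov and ignores the trisubstituted olefin, and the primary alkylborane should undergo B-alkyl Suzuki–Miyaura coupling with the hindered dienyl triflate as it does with 2,6,6-trimethylcyclohexenyl triflates; the E olefin is retained and no stereocentre is formed.

Step 6
Reactants: 10 tert-butyl{[(2E)-3,7-dimethyl-6-(prop-1-en-2-yl)octa-2,6-dien-1-yl]oxy}dimethylsilane; 11 acrolein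
Product: 12 3-[(3E)-5-{[tert-butyl(dimethyl)silyl]oxy}-3-methylpent-3-en-1-yl]-2,2,4-trimethylcyclohex-3-ene-1-carbaldehyde (racemic at C1)
Conditions: 11 (3 equiv), Me2AlCl (30 mol%), CH2Cl2, −78 to −30 °C; quench with Et3N, then aqueous NaHCO3
Reagents that add atoms: none
Why: Lewis acid-catalysed normal-demand Diels–Alder reaction in which Me2AlCl-complexed acrolein adds across the tetrasubstituted diene of 10 in a concerted but strongly asynchronous [4+2]: the bond from the unhindered diene CH2 terminus (ring C3) to the acrolein β-carbon (ring C4) runs ahead of the bond from the isopropylidene carbon (quaternary ring C6) to the α-carbon (ring C5), so both ring bonds form in one operation and the tetrasubstituted C1=C2 olefin is left exactly where the target has it. The closest known reaction type is the Lewis acid-catalysed cycloaddition of acrolein and acrylates to 1,1-disubstituted and 2,3-disubstituted butadienes, with the formyl group as a removable activating group (acrolein as an ethylene equivalent). The cyclohexene is closed by intermolecular [4+2] cycloaddition, suprafacial on both partners. The only new stereocentre, the formyl-bearing ring C5, is not controlled and need not be, because it becomes a CH2 group in step 7; for the same reason both regioisomers would converge, although the adduct drawn (CHO next to CMe2) is expected from the larger HOMO coefficient at the CH2 terminus. The step needs chemoselectivity for the diene over the isolated trisubstituted olefin and the allylic silyl ether, which the higher HOMO of the fully alkylated diene, the low temperature and the proton-scavenging Lewis acid should secure against ene and cationic pathways. The cisoid geometry, although strained by the inside methyl group, should be reachable because the 2-methyl and 3-alkyl groups destabilise the transoid form at least as much.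

Step 7
Reactants: 12 3-[(3E)-5-{[tert-butyl(dimethyl)silyl]oxy}-3-methylpent-3-en-1-yl]-2,2,4-trimethylcyclohex-3-ene-1-carbaldehyde
Product: 13 tert-butyl(dimethyl){[(2E)-3-methyl-5-(2,6,6-trimethylcyclohex-1-en-1-yl)pent-2-en-1-yl]oxy}silane
Conditions: RhCl(PPh3)3 (1.1 equiv), PhCN, 130 °C
Reagents that add atoms: none
Why: Tsuji–Wilkinson decarbonylation (oxidative addition of the formyl C–H to monovalent rhodium, CO extrusion, C–H reductive elimination) should replace CHO by H under neutral conditions, erasing the stereocentre of 12 and tolerating the silyl ether and the olefins.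

Step 8
Reactants: 13 tert-butyl(dimethyl){[(2E)-3-methyl-5-(2,6,6-trimethylcyclohex-1-en-1-yl)pent-2-en-1-yl]oxy}silane
Product: 14 (2E)-3-methyl-5-(2,6,6-trimethylcyclohex-1-en-1-yl)pent-2-en-1-ol (β-monocyclofarnesol)
Conditions: Bu4NF, THF, 0 °C to rt
Reagents that add atoms: none
Why: Fluoride-mediated cleavage of the silyl ether.

Step 9
Reactants: 14 (2E)-3-methyl-5-(2,6,6-trimethylcyclohex-1-en-1-yl)pent-2-en-1-ol
Product: 15 2-[(3E)-5-bromo-3-methylpent-3-en-1-yl]-1,3,3-trimethylcyclohex-1-ene
Conditions: PBr3 (0.4 equiv), pyridine (cat.), Et2O, −10 °C; used crude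
Reagents that add atoms: phosphorus tribromide, BrP(Br)Br
Why: Low-temperature, pyridine-buffered bromination of a primary allylic alcohol is the standard preparation of farnesyl-type bromides and keeps the E olefin.

Step 10
Reactants: 15 2-[(3E)-5-bromo-3-methylpent-3-en-1-yl]-1,3,3-trimethylcyclohex-1-ene; 16 2-methylprop-2-en-1-ol
Product: 18 (5E)-6-methyl-2-methylidene-8-(2,6,6-trimethylcyclohex-1-en-1-yl)oct-5-en-1-ol, via dilithium dianion 17 (not isolated)
Conditions: 16 (3 equiv), n-BuLi (6 equiv), TMEDA, Et2O, 0 °C to rt; then 15, THF, −78 to 0 °C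
Reagents that add atoms: none
Why: The alkoxide-directed allylic dianion of methallyl alcohol is a 2-(hydroxymethyl)allyl anion equivalent that should be C-alkylated by the primary allylic bromide in an SN2 reaction, either terminus of its symmetrical allyl unit giving the same product.

Step 11
Reactants: 18 (5E)-6-methyl-2-methylidene-8-(2,6,6-trimethylcyclohex-1-en-1-yl)oct-5-en-1-ol
Product: 19 (5E)-6-methyl-2-methylidene-8-(2,6,6-trimethylcyclohex-1-en-1-yl)oct-5-enal
Conditions: MnO2 (activated, excess), CH2Cl2, rt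
Reagents that add atoms: none
Why: MnO2 oxidises allylic alcohols selectively to enals without touching isolated olefins.

Step 12
Reactants: 19 (5E)-6-methyl-2-methylidene-8-(2,6,6-trimethylcyclohex-1-en-1-yl)oct-5-enal
Product: 20 (5E)-6-methyl-2-methylidene-8-(2,6,6-trimethylcyclohex-1-en-1-yl)oct-5-enoic acid
Conditions: NaClO2, NaH2PO4, 2-methylbut-2-ene (large excess), t-BuOH/H2O, 0 °C to rt
Reagents that add atoms: sodium chlorite, [Na+].[O-]Cl=O
Why: Pinnick oxidation converts the enal into the acrylic acid, with 2-methylbut-2-ene scavenging HOCl so that the electron-rich olefins are not chlorinated.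

Step 13
Reactants: 21 furan-3-carbaldehyde; 22 B-allyldiisopinocampheylborane (both isopinocampheyl groups from (−)-α-pinene)
Product: 24 (1R)-1-(furan-3-yl)but-3-en-1-ol, via borinate ester 23 (not isolated)
Conditions: Et2O, −78 °C; then 3 M NaOH, 30% H2O2, 0 °C to rt
Reagents that add atoms: none
Why: Brown allylation through a chair Zimmerman–Traxler transition state, in which the isopinocampheyl groups from (−)-α-pinene direct allyl transfer to the aldehyde face that gives the R alcohol with aryl-type aldehydes; this sets the only stereocentre of the target.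

Step 14
Reactants: 20 (5E)-6-methyl-2-methylidene-8-(2,6,6-trimethylcyclohex-1-en-1-yl)oct-5-enoic acid; 24 (1R)-1-(furan-3-yl)but-3-en-1-ol
Product: 25 (1R)-1-(furan-3-yl)but-3-en-1-yl (5E)-6-methyl-2-methylidene-8-(2,6,6-trimethylcyclohex-1-en-1-yl)oct-5-enoate
Conditions: DCC, DMAP (cat.), CH2Cl2, 0 °C to rt
Reagents that add atoms: none
Why: Steglich esterification acylates the hydroxyl oxygen, so the stereocentre is retained.

Step 15
Reactants: 25 (1R)-1-(furan-3-yl)but-3-en-1-yl (5E)-6-methyl-2-methylidene-8-(2,6,6-trimethylcyclohex-1-en-1-yl)oct-5-enoate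
Product: 26 (6R)-6-(furan-3-yl)-3-[(3E)-4-methyl-6-(2,6,6-trimethylcyclohex-1-en-1-yl)hex-3-en-1-yl]-5,6-dihydro-2H-pyran-2-one
Conditions: RuCl2(=CHPh)(PCy3)(H2IMes) (second-generation Grubbs catalyst, 5–10 mol%), CH2Cl2 (5 mM), 40 °C
Reagents that add atoms: none
Why: Ring-closing metathesis between the monosubstituted olefin and the 1,1-disubstituted acrylate closes the six-membered unsaturated lactone (the tri- and tetrasubstituted olefins are inert to the catalyst), and the ring holds the carbonyl carbon (the future CH2OH) cis to chain C2 across the new C3=C4 bond, which is the Z geometry of the target.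

Step 16
Reactants: 26 (6R)-6-(furan-3-yl)-3-[(3E)-4-methyl-6-(2,6,6-trimethylcyclohex-1-en-1-yl)hex-3-en-1-yl]-5,6-dihydro-2H-pyran-2-one
Product: 27 (1R,3Z,7E)-1-(furan-3-yl)-4-(hydroxymethyl)-8-methyl-10-(2,6,6-trimethylcyclohex-1-en-1-yl)deca-3,7-dien-1-ol
Conditions: i-Bu2AlH (4 equiv), CH2Cl2, −78 to 0 °C; aqueous KNaC4H4O6 (Rochelle salt)
Reagents that add atoms: none
Why: Exhaustive 1,2-reduction of the unsaturated lactone opens the temporary ring to the Z allylic alcohol and the secondary carbinol without touching olefin geometry or the stereocentre.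

Step 17
Reactants: 27 (1R,3Z,7E)-1-(furan-3-yl)-4-(hydroxymethyl)-8-methyl-10-(2,6,6-trimethylcyclohex-1-en-1-yl)deca-3,7-dien-1-ol
Product: 29 5-hydroxy-4-[(1R,3Z,7E)-1-hydroxy-4-(hydroxymethyl)-8-methyl-10-(2,6,6-trimethylcyclohex-1-en-1-yl)deca-3,7-dien-1-yl]furan-2(5H)-one (epimers at the hemiacetal carbon), via furan endoperoxide 28 (not isolated)
Conditions: O2, visible light, 5,10,15,20-tetraphenylporphyrin (cat.), i-Pr2NEt (excess), CH2Cl2, −78 °C
Reagents that add atoms: dioxygen (as singlet oxygen), O=O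
Why: Singlet oxygen adds [4+2] across the furan, the fastest acceptor at −78 °C, and the hindered amine removes the less hindered bridgehead proton (remote from the side chain), so the endoperoxide should collapse to the 4-substituted 5-hydroxybutenolide, as in the known oxidation of 3-alkylfurans bearing the same ring and trisubstituted olefins.

Step 18
Reactants: 29 5-hydroxy-4-[(1R,3Z,7E)-1-hydroxy-4-(hydroxymethyl)-8-methyl-10-(2,6,6-trimethylcyclohex-1-en-1-yl)deca-3,7-dien-1-yl]furan-2(5H)-one
Product: 31 4-[(1R,3Z,7E)-1-hydroxy-4-(hydroxymethyl)-8-methyl-10-(2,6,6-trimethylcyclohex-1-en-1-yl)deca-3,7-dien-1-yl]furan-2(5H)-one, via sodium hydroxy carboxylate 30 (not isolated)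
Conditions: NaBH4, EtOH/THF, 0 °C; then 1 M HCl to pH 2, rt
Reagents that add atoms: none
Why: The hydroxybutenolide is a masked cis-formyl acrylate, so borohydride reduces the ring-opened aldehyde and acidification closes the butenolide with the carbonyl remote from the side chain; the carbinol stereocentre is untouched and the secondary hydroxyl cannot lactonise because it lies trans to the carboxyl group.

**Compound list**
1 | N-methoxy-N,2-dimethylpropanamide | CC(C)C(=O)N(C)OC | starting material
2 | isopropenylmagnesium bromide | CC(=C)[Mg]Br | starting material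
3 | 2,4-dimethylpent-1-en-3-one | CC(C)C(=O)C(C)=C | intermediate
4 | potassium 2,4-dimethylpenta-1,3-dien-3-olate (not isolated) | CC(C)=C([O-])C(C)=C.[K+] | intermediate
5 | 2,4-dimethylpenta-1,3-dien-3-yl trifluoromethanesulfonate | CC(C)=C(OS(=O)(=O)C(F)(F)F)C(C)=C | intermediate
6 | (2E)-3-methylpent-2-en-4-yn-1-ol | C#C/C(C)=C/CO | starting material
7 | tert-butyl(dimethyl){[(2E)-3-methylpent-2-en-4-yn-1-yl]oxy}silane | C#C/C(C)=C/CO[Si](C)(C)C(C)(C)C | intermediate
8 | tert-butyl(dimethyl){[(2E)-3-methylpenta-2,4-dien-1-yl]oxy}silane | C=C/C(C)=C/CO[Si](C)(C)C(C)(C)C | intermediate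
9 | 9-[(3E)-5-{[tert-butyl(dimethyl)silyl]oxy}-3-methylpent-3-en-1-yl]-9-borabicyclo[3.3.1]nonane (not isolated) | CC(C)(C)[Si](C)(C)OC/C=C(\C)CCB1C2CCCC1CCC2 | intermediate
10 | tert-butyl{[(2E)-3,7-dimethyl-6-(prop-1-en-2-yl)octa-2,6-dien-1-yl]oxy}dimethylsilane | C=C(C)C(=C(C)C)CC/C(C)=C/CO[Si](C)(C)C(C)(C)C | intermediate
11 | acrolein (prop-2-enal) | C=CC=O | starting material
12 | 3-[(3E)-5-{[tert-butyl(dimethyl)silyl]oxy}-3-methylpent-3-en-1-yl]-2,2,4-trimethylcyclohex-3-ene-1-carbaldehyde (racemic at C1) | CC1=C(CC/C(C)=C/CO[Si](C)(C)C(C)(C)C)C(C)(C)C(C=O)CC1 | intermediate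
13 | tert-butyl(dimethyl){[(2E)-3-methyl-5-(2,6,6-trimethylcyclohex-1-en-1-yl)pent-2-en-1-yl]oxy}silane | CC1=C(CC/C(C)=C/CO[Si](C)(C)C(C)(C)C)C(C)(C)CCC1 | intermediate
14 | (2E)-3-methyl-5-(2,6,6-trimethylcyclohex-1-en-1-yl)pent-2-en-1-ol | CC1=C(CC/C(C)=C/CO)C(C)(C)CCC1 | intermediate
15 | 2-[(3E)-5-bromo-3-methylpent-3-en-1-yl]-1,3,3-trimethylcyclohex-1-ene | CC1=C(CC/C(C)=C/CBr)C(C)(C)CCC1 | intermediate
16 | 2-methylprop-2-en-1-ol | C=C(C)CO | starting material
17 | dilithium dianion of 2-methylprop-2-en-1-ol (not isolated) | [Li]CC(=C)CO[Li] | intermediate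
18 | (5E)-6-methyl-2-methylidene-8-(2,6,6-trimethylcyclohex-1-en-1-yl)oct-5-en-1-ol | CC1=C(CC/C(C)=C/CCC(=C)CO)C(C)(C)CCC1 | intermediate
19 | (5E)-6-methyl-2-methylidene-8-(2,6,6-trimethylcyclohex-1-en-1-yl)oct-5-enal | CC1=C(CC/C(C)=C/CCC(=C)C=O)C(C)(C)CCC1 | intermediate
20 | (5E)-6-methyl-2-methylidene-8-(2,6,6-trimethylcyclohex-1-en-1-yl)oct-5-enoic acid | CC1=C(CC/C(C)=C/CCC(=C)C(=O)O)C(C)(C)CCC1 | intermediate
21 | furan-3-carbaldehyde | O=Cc1ccoc1 | starting material
22 | B-allyldiisopinocampheylborane, isopinocampheyl groups from (−)-α-pinene | C=CCB([C@H]1C[C@H]2C[C@@H]([C@@H]1C)C2(C)C)[C@H]1C[C@H]2C[C@@H]([C@@H]1C)C2(C)C | starting material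
23 | (1R)-1-(furan-3-yl)but-3-en-1-yl diisopinocampheylborinate (not isolated) | C=CC[C@@H](OB([C@H]1C[C@H]2C[C@@H]([C@@H]1C)C2(C)C)[C@H]1C[C@H]2C[C@@H]([C@@H]1C)C2(C)C)c1ccoc1 | intermediate
24 | (1R)-1-(furan-3-yl)but-3-en-1-ol | C=CC[C@@H](O)c1ccoc1 | intermediate
25 | (1R)-1-(furan-3-yl)but-3-en-1-yl (5E)-6-methyl-2-methylidene-8-(2,6,6-trimethylcyclohex-1-en-1-yl)oct-5-enoate | CC1=C(CC/C(C)=C/CCC(=C)C(=O)O[C@H](CC=C)c2ccoc2)C(C)(C)CCC1 | intermediate
26 | (6R)-6-(furan-3-yl)-3-[(3E)-4-methyl-6-(2,6,6-trimethylcyclohex-1-en-1-yl)hex-3-en-1-yl]-5,6-dihydro-2H-pyran-2-one | CC1=C(CC/C(C)=C/CCC2=CC[C@H](c3ccoc3)OC2=O)C(C)(C)CCC1 | intermediate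
27 | (1R,3Z,7E)-1-(furan-3-yl)-4-(hydroxymethyl)-8-methyl-10-(2,6,6-trimethylcyclohex-1-en-1-yl)deca-3,7-dien-1-ol | CC1=C(CC/C(C)=C/CC/C(=C/C[C@@H](O)c2ccoc2)CO)C(C)(C)CCC1 | intermediate
28 | 2,3,7-trioxabicyclo[2.2.1]hept-5-ene endoperoxide of 27, side chain on C5 (not isolated) | CC1=C(CC/C(C)=C/CC/C(=C/C[C@@H](O)C2=CC3OOC2O3)CO)C(C)(C)CCC1 | intermediate
29 | 5-hydroxy-4-[(1R,3Z,7E)-1-hydroxy-4-(hydroxymethyl)-8-methyl-10-(2,6,6-trimethylcyclohex-1-en-1-yl)deca-3,7-dien-1-yl]furan-2(5H)-one | CC1=C(CC/C(C)=C/CC/C(=C/C[C@@H](O)C2=CC(=O)OC2O)CO)C(C)(C)CCC1 | intermediate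
30 | sodium (2E)-4-hydroxy-3-[(1R,3Z,7E)-1-hydroxy-4-(hydroxymethyl)-8-methyl-10-(2,6,6-trimethylcyclohex-1-en-1-yl)deca-3,7-dien-1-yl]but-2-enoate, carboxylate cis to CH2OH (not isolated) | CC1=C(CC/C(C)=C/CC/C(=C/C[C@@H](O)/C(CO)=C/C(=O)[O-])CO)C(C)(C)CCC1.[Na+] | intermediate
31 | 4-[(1R,3Z,7E)-1-hydroxy-4-(hydroxymethyl)-8-methyl-10-(2,6,6-trimethylcyclohex-1-en-1-yl)deca-3,7-dien-1-yl]furan-2(5H)-one | CC1=C(CC/C(C)=C/CC/C(=C/C[C@@H](O)C2=CC(=O)OC2)CO)C(C)(C)CCC1 | target

**Step count and risks**
Total steps: 18. Longest linear sequence: 15 steps (from 6 through steps 3–12 and 14–18).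

Steps most likely to fail:

1. Step 6 (key Diels–Alder reaction). The Lewis acid may trigger an ene reaction or cationic oligomerisation of the electron-rich diene faster than cycloaddition, or conversion may stall because the cisoid conformer is strained. The fallback sets out from 10 and avoids any acid: a thermal or high-pressure Diels–Alder reaction with phenyl vinyl sulfone (toluene, 150 °C, sealed tube, or CH2Cl2 at 12 kbar, 40 °C) should give tert-butyl({(2E)-5-[5-(benzenesulfonyl)-2,6,6-trimethylcyclohex-1-en-1-yl]-3-methylpent-2-en-1-yl}oxy)dimethylsilane F1. Reductive desulfonylation with Na(Hg) and Na2HPO4 in MeOH/THF (−20 °C to rt) then returns to the route at 13.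

2. Step 7 (decarbonylation). Oxidative addition at the hindered formyl group may be slow, and β-hydride elimination or rhodium hydride-mediated double-bond migration may compete. The fallback sets out from 12: Pinnick oxidation (NaClO2, NaH2PO4, 2-methylbut-2-ene) should give 3-[(3E)-5-{[tert-butyl(dimethyl)silyl]oxy}-3-methylpent-3-en-1-yl]-2,2,4-trimethylcyclohex-3-ene-1-carboxylic acid F2. Coupling with N-hydroxypyridine-2-thione (DCC, DMAP) gives the Barton ester, 2-thioxopyridin-1(2H)-yl 3-[(3E)-5-{[tert-butyl(dimethyl)silyl]oxy}-3-methylpent-3-en-1-yl]-2,2,4-trimethylcyclohex-3-ene-1-carboxylate F3. Barton reductive decarboxylation (t-BuSH, visible light, benzene) returns to the route at 13.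

3. Step 10 (dianion alkylation). SN2' attack at the tertiary terminus of the allylic bromide, O-alkylation of the dianion, or decomposition of the labile bromide may erode the coupling. The fallback sets out from 14 and makes the same bond by a regiochemically fixed cross-coupling. MnO2 oxidation gives (2E)-3-methyl-5-(2,6,6-trimethylcyclohex-1-en-1-yl)pent-2-enal F4. Wittig methylenation (Ph3P=CH2, THF) gives 1,3,3-trimethyl-2-[(3E)-3-methylhexa-3,5-dien-1-yl]cyclohex-1-ene F5. Hydroboration of the terminal vinyl group with 9-BBN gives 9-[(3E)-4-methyl-6-(2,6,6-trimethylcyclohex-1-en-1-yl)hex-3-en-1-yl]-9-borabicyclo[3.3.1]nonane F6, and B-alkyl Suzuki–Miyaura coupling of this borane with commercial 2-bromoprop-2-en-1-ol (PdCl2(dppf), aqueous K3PO4, DMF) returns to the route at 18.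

**Further compounds**
F1 | step 6 | tert-butyl({(2E)-5-[5-(benzenesulfonyl)-2,6,6-trimethylcyclohex-1-en-1-yl]-3-methylpent-2-en-1-yl}oxy)dimethylsilane | CC1=C(CC/C(C)=C/CO[Si](C)(C)C(C)(C)C)C(C)(C)C(S(=O)(=O)c2ccccc2)CC1
F2 | step 7 | 3-[(3E)-5-{[tert-butyl(dimethyl)silyl]oxy}-3-methylpent-3-en-1-yl]-2,2,4-trimethylcyclohex-3-ene-1-carboxylic acid | CC1=C(CC/C(C)=C/CO[Si](C)(C)C(C)(C)C)C(C)(C)C(C(=O)O)CC1
F3 | step 7 | 2-thioxopyridin-1(2H)-yl 3-[(3E)-5-{[tert-butyl(dimethyl)silyl]oxy}-3-methylpent-3-en-1-yl]-2,2,4-trimethylcyclohex-3-ene-1-carboxylate | CC1=C(CC/C(C)=C/CO[Si](C)(C)C(C)(C)C)C(C)(C)C(C(=O)ON2C=CC=CC2=S)CC1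
F4 | step 10 | (2E)-3-methyl-5-(2,6,6-trimethylcyclohex-1-en-1-yl)pent-2-enal | CC1=C(CC/C(C)=C/C=O)C(C)(C)CCC1
F5 | step 10 | 1,3,3-trimethyl-2-[(3E)-3-methylhexa-3,5-dien-1-yl]cyclohex-1-ene | CC1=C(CC/C(C)=C/C=C)C(C)(C)CCC1
F6 | step 10 | 9-[(3E)-4-methyl-6-(2,6,6-trimethylcyclohex-1-en-1-yl)hex-3-en-1-yl]-9-borabicyclo[3.3.1]nonane | CC1=C(CC/C(C)=C/CCB2C3CCCC2CCC3)C(C)(C)CCC1
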